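Numbering: ring A is C1 (carries the methylidene), C2 (CH2), C3=C4, C5 (CMe2), C6 (CH). C7 is the carbinol and C8=C9 the chain alkene (Me on C9). Ring B is C10 (CH) to C15, with C13 the tertiary carbinol and C14 the CHBr.
Cuts: first C7–C8 (aldehyde plus alkenyl iodide), then C1–C6 of ring A (enol silane carbon onto a terminal alkyne), then C3=C4 (Wittig). The ring B carbocycle comes from (S)-limonene, so only its C9 side chain and the C13/C14 heteroatoms have to be made.
Enabling feature: in ring A the C1 methylidene stands directly beside C6, and C6 is the alpha-carbon of C7 at the carbonyl level. A 1,1-disubstituted alkene next to an enolisable CH is the imprint of an enol carbon adding to the inner carbon of a terminal alkyne. The C5 gem-dimethyl group and the cis C3=C4 alkene already fold the open chain towards that six-membered closure.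
Forward order: the C7-to-C1 chain is built linearly, ring A is closed by gold catalysis, ring B is dressed separately, and the halves are joined last at C7–C8 with nothing left to deprotect.
Stereochemistry: C10 comes from limonene. C13 and C14 are relayed from C10 by trans-diaxial epoxide hydrolysis and then SN2 inversion at C14; Br and OH are cis, so direct bromohydrin formation would give the wrong C14 epimer. C6 comes from the chiral gold catalyst and C7 from Felkin–Anh addition anti to C5. The Wittig step sets Z-C3=C4 and syn carboalumination sets E-C8=C9.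

Key step: step 7

Assumption: step 7 is written for the ligand enantiomer that delivers (R)-12, to be fixed in a first screen because the sense of induction of a digold bisphosphine in a six-membered closure cannot be derived from the five-membered cases. Both enantiomers of the ligand are equally available.

Step 1
Reactants: 1 methyl 3,3-dimethylpent-4-enoate
Product: 3 methyl 3,3-dimethyl-4-oxobutanoate, via secondary ozonide 2 (not isolated)
Conditions: O3, CH2Cl2, −78 °C; then Me2S, −78 °C to rt
Reagents that add atoms: ozone, [O-][O+]=O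
Why: Ozonolysis with reductive work-up cleaves the only alkene and should give the non-enolisable aldehyde (future C4) on the C5 gem-dimethyl carbon, with the C6–C7 arm already present as the ester.

Step 2
Reactants: 4 (4-bromobut-1-yn-1-yl)trimethylsilane
Product: 5 triphenyl[4-(trimethylsilyl)but-3-yn-1-yl]phosphonium bromide
Conditions: PPh3, MeCN, reflux
Reagents that add atoms: triphenylphosphine, c1ccc(cc1)P(c1ccccc1)c1ccccc1
Why: SN2 quaternisation of triphenylphosphine by a primary bromide is the standard entry to a Wittig salt, and the C-silyl group keeps the alkyne terminus from being deprotonated in the next step.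

Step 3
Reactants: 5 triphenyl[4-(trimethylsilyl)but-3-yn-1-yl]phosphonium bromide; 3 methyl 3,3-dimethyl-4-oxobutanoate
Product: 7 methyl (4Z)-3,3-dimethyl-8-(trimethylsilyl)oct-4-en-7-ynoate, via phosphonium ylide 6 (not isolated)
Conditions: 5, NaN(SiMe3)2, THF, −78 °C; then 3, −78 °C to rt
Reagents that add atoms: none
Why: A lithium-free Wittig reaction of a non-stabilised ylide with an alpha-quaternary aldehyde passes through the cis-oxaphosphetane and should give the Z C3=C4 alkene; the ylide is made and consumed cold so that beta-elimination of PPh3 cannot compete and the ester is not attacked.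

Step 4
Reactants: 7 methyl (4Z)-3,3-dimethyl-8-(trimethylsilyl)oct-4-en-7-ynoate
Product: 8 methyl (4Z)-3,3-dimethyloct-4-en-7-ynoate
Conditions: K2CO3 (cat.), MeOH, 0 °C
Reagents that add atoms: none
Why: Base-catalysed methanolysis (protiodesilylation) cleaves only the C(sp)–Si bond; methoxide is too weak a base to move the skipped enyne into conjugation, and exchange at the methyl ester is degenerate in methanol.

Step 5
Reactants: 8 methyl (4Z)-3,3-dimethyloct-4-en-7-ynoate
Product: 10 (4Z)-3,3-dimethyloct-4-en-7-ynal, via aluminium hemiacetal 9 (not isolated)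
Conditions: i-Bu2AlH (1.05 equiv), CH2Cl2, −78 °C; then MeOH, aq. potassium sodium tartrate
Reagents that add atoms: none
Why: Partial ester reduction with one equivalent of i-Bu2AlH stops at the tetrahedral aluminium hemiacetal, which persists at −78 °C beside the hindered C5 centre and collapses to the aldehyde only on work-up; alkyne and alkene are not hydroaluminated in the cold.

Step 6
Reactants: 10 (4Z)-3,3-dimethyloct-4-en-7-ynal
Product: 11 tert-butyl{[(1E,4Z)-3,3-dimethylocta-1,4-dien-7-yn-1-yl]oxy}dimethylsilane
Conditions: TBSOTf, Et3N, CH2Cl2, 0 °C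
Reagents that add atoms: tert-butyldimethylsilyl trifluoromethanesulfonate, CC(C)(C)[Si](C)(C)OS(=O)(=O)C(F)(F)F
Why: Soft enolisation (silyl triflate activation, deprotonation at C6 by the amine) needs no strong base, so the alkyne C–H and the doubly activated C2 methylene are left alone; the bulky tertiary C5 substituent should turn away from the silyloxy group to favour the E enol silane, and any Z isomer is removed on Et3N-deactivated silica.

Step 7
Reactants: 11 tert-butyl{[(1E,4Z)-3,3-dimethylocta-1,4-dien-7-yn-1-yl]oxy}dimethylsilane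
Product: 12 (1R)-6,6-dimethyl-2-methylidenecyclohex-4-ene-1-carbaldehyde
Conditions: [DTBM-SEGPHOS](AuCl)2 (3 mol %, enantiomer that gives (R)-12), AgSbF6 (6 mol %, AgCl filtered off), i-PrOH (1.5 equiv), CH2Cl2, −20 °C
Reagents that add atoms: none
Why: Proposed new method: the cationic monovalent gold centre binds the terminal alkyne of 11, the nucleophilic enol silane carbon C6 adds anti to gold at the inner alkyne carbon C1, isopropanol strips the silyl group from the silyloxocarbenium ion so formed, and the released proton cleaves the vinyl–gold bond to leave the C1 methylidene and the free aldehyde. The closest known reaction type is the gold-catalysed Conia-ene carbocyclisation of silyl enol ethers onto alkynes, which is established for 5-exo, 5-endo and racemic 6-exo closures but has been made enantioselective only for five-membered rings. Ring A closes in the 6-exo-dig mode, since the Markovnikov polarisation of a terminal alkyne places the developing charge on C1 and disfavours the 7-endo path. The single new stereocentre C6 is decided by which face of the geometrically pure E enol silane the bulky chiral digold bisphosphine allows to reach the bound alkyne, with no substrate bias. The step needs exo regioselectivity, a closure faster than alcohol addition to the alkyne, and no drift of the C1 or C3=C4 alkenes into conjugation with the aldehyde. The Thorpe–Ingold effect of the C5 gem-dimethyl group and the cis C3=C4 alkene shorten the C6-to-C1 distance, the hindered alcohol is a poor nucleophile towards the alkyne, and the medium stays neutral and cold.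

Step 8
Reactants: 13 (S)-(−)-limonene
Product: 15 1-[(1S)-4-methylcyclohex-3-en-1-yl]ethan-1-one, via side-chain diol 14 (not isolated)
Conditions: K2OsO4·2H2O (1 mol %), NMO (1.0 equiv), acetone/H2O, 0 °C; then NaIO4, rt
Reagents that add atoms: N-methylmorpholine N-oxide, C[N+]1([O-])CCOCC1; water, O
Why: Catalytic osmium tetroxide dihydroxylation is sterically governed, so with limiting oxidant the unhindered 1,1-disubstituted alkene should react ahead of the ring trisubstituted one, and periodate glycol cleavage then gives the methyl ketone under neutral conditions that leave C10 untouched.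

Step 9
Reactants: 15 1-[(1S)-4-methylcyclohex-3-en-1-yl]ethan-1-one
Product: 17 (4S)-4-ethynyl-1-methylcyclohex-1-ene, via enol phosphate 16 (not isolated)
Conditions: LiN(i-Pr)2, THF, −78 °C; ClP(O)(OEt)2, −78 °C to rt; then LiN(i-Pr)2 (2.3 equiv), −78 °C to rt
Reagents that add atoms: none
Why: Kinetic deprotonation at the methyl group, O-phosphorylation and E2 loss of diethyl phosphate (methyl ketone to terminal alkyne by enol phosphate elimination) never involve the C10–H bond, and the ring alkene serves as a base-stable mask for the later bromohydrin.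

Step 10
Reactants: 17 (4S)-4-ethynyl-1-methylcyclohex-1-ene
Product: 19 (4S)-4-[(1E)-1-iodoprop-1-en-2-yl]-1-methylcyclohex-1-ene, via alkenylalane 18 (not isolated)
Conditions: AlMe3, Cp2ZrCl2 (20 mol %), CH2Cl2, 0 °C to rt; then I2, THF, −30 °C
Reagents that add atoms: trimethylaluminium, C[Al](C)C; iodine, II
Why: Zirconium-catalysed Negishi carboalumination adds methyl (to C9) and aluminium (to C8) syn across the terminal alkyne, and iodinolysis with retention should give the E iodoalkene, the trisubstituted ring alkene being inert to carbometalation.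

Step 11
Reactants: 19 (4S)-4-[(1E)-1-iodoprop-1-en-2-yl]-1-methylcyclohex-1-ene
Product: 22 (1R,2R,4S)-4-[(1E)-1-iodoprop-1-en-2-yl]-1-methylcyclohexane-1,2-diol, via (1S,4S,6R)-epoxide 20 (not isolated), via (1R,4S,6S)-epoxide 21 (not isolated)
Conditions: mCPBA (1.0 equiv), CH2Cl2, 0 °C; then crude epoxides, HClO4 (cat.), THF/H2O, 0 °C to rt
Reagents that add atoms: 3-chloroperoxybenzoic acid, O=C(OO)c1cccc(Cl)c1; water, O
Why: Prilezhaev epoxidation picks the electron-rich ring alkene over the iodoalkene, and acid hydrolysis under the Fürst–Plattner rule opens 20 at C13 and 21 at C14, so both epoxides should converge on the one trans-diaxial diol in which C10 has fixed C13 as R (final) and C14 as R (to be inverted).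

Step 12
Reactants: 22 (1R,2R,4S)-4-[(1E)-1-iodoprop-1-en-2-yl]-1-methylcyclohexane-1,2-diol
Product: 24 (1R,2R,5S)-5-[(1E)-1-iodoprop-1-en-2-yl]-2-methyl-2-[(trimethylsilyl)oxy]cyclohexyl chloromethanesulfonate, via hydroxy chloromethanesulfonate 23 (not isolated)
Conditions: ClCH2SO2Cl, 2,6-lutidine, CH2Cl2, 0 °C; then TMSOTf, −78 to 0 °C
Reagents that add atoms: chloromethanesulfonyl chloride, ClCS(=O)(=O)Cl; trimethylsilyl trifluoromethanesulfonate, C[Si](C)(C)OS(=O)(=O)C(F)(F)F
Why: Selective O-sulfonylation takes the secondary C14 hydroxyl because the tertiary one is too hindered, and O-silylation of C13–OH with the silyl triflate then masks the antiperiplanar oxygen that would otherwise close to the epoxide during the displacement.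

Step 13
Reactants: 24 (1R,2R,5S)-5-[(1E)-1-iodoprop-1-en-2-yl]-2-methyl-2-[(trimethylsilyl)oxy]cyclohexyl chloromethanesulfonate
Product: 26 (1R,2S,4S)-2-bromo-4-[(1E)-1-iodoprop-1-en-2-yl]-1-methylcyclohexan-1-ol, via bromo silyl ether 25 (not isolated)
Conditions: LiBr (10 equiv), THF, 50 °C; then 1 M HCl, THF, 0 °C
Reagents that add atoms: lithium bromide, [Li+].[Br-]
Why: SN2 displacement of the activated axial chloromethanesulfonate by the weakly basic bromide proceeds with inversion, so bromine should arrive equatorial at C14 (S) and cis to the axial C13 oxygen, and brief mild acid then removes the trimethylsilyl ether.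

Step 14
Reactants: 12 (1R)-6,6-dimethyl-2-methylidenecyclohex-4-ene-1-carbaldehyde; 26 (1R,2S,4S)-2-bromo-4-[(1E)-1-iodoprop-1-en-2-yl]-1-methylcyclohexan-1-ol
Product: 28 (1R,2S,4S)-2-bromo-4-{(2E,4R)-4-[(1R)-6,6-dimethyl-2-methylidenecyclohex-4-en-1-yl]-4-hydroxybut-2-en-2-yl}-1-methylcyclohexan-1-ol, via alkenylchromium reagent 27 (not isolated)
Conditions: CrCl2 (4 equiv), NiCl2 (1 mol %), DMSO, rt
Reagents that add atoms: none
Why: In the Nozaki–Hiyama–Kishi coupling nickel inserts into the C–I bond with retention of the E geometry and hands the alkenyl group to chromium, giving a non-basic nucleophile that tolerates the free tertiary alcohol, the unactivated secondary bromide and the isomerisation-prone aldehyde; Felkin–Anh attack anti to the quaternary C5 and past the C6–H should set C7 as R.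

Compound list
1 | methyl 3,3-dimethylpent-4-enoate | C=CC(C)(C)CC(=O)OC | starting material
2 | methyl 3-methyl-3-(1,2,4-trioxolan-3-yl)butanoate (secondary ozonide) | COC(=O)CC(C)(C)C1OCOO1 | intermediate
3 | methyl 3,3-dimethyl-4-oxobutanoate | COC(=O)CC(C)(C)C=O | intermediate
4 | (4-bromobut-1-yn-1-yl)trimethylsilane | C[Si](C)(C)C#CCCBr | starting material
5 | triphenyl[4-(trimethylsilyl)but-3-yn-1-yl]phosphonium bromide | C[Si](C)(C)C#CCC[P+](c1ccccc1)(c1ccccc1)c1ccccc1.[Br-] | intermediate
6 | triphenyl[4-(trimethylsilyl)but-3-yn-1-ylidene]-λ5-phosphane (ylide) | C[Si](C)(C)C#CCC=P(c1ccccc1)(c1ccccc1)c1ccccc1 | intermediate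
7 | methyl (4Z)-3,3-dimethyl-8-(trimethylsilyl)oct-4-en-7-ynoate | COC(=O)CC(C)(C)/C=C\CC#C[Si](C)(C)C | intermediate
8 | methyl (4Z)-3,3-dimethyloct-4-en-7-ynoate | C#CC/C=C\C(C)(C)CC(=O)OC | intermediate
9 | {[(4Z)-1-methoxy-3,3-dimethyloct-4-en-7-yn-1-yl]oxy}bis(2-methylpropyl)alumane (aluminium hemiacetal) | C#CC/C=C\C(C)(C)CC(OC)O[Al](CC(C)C)CC(C)C | intermediate
10 | (4Z)-3,3-dimethyloct-4-en-7-ynal | C#CC/C=C\C(C)(C)CC=O | intermediate
11 | tert-butyl{[(1E,4Z)-3,3-dimethylocta-1,4-dien-7-yn-1-yl]oxy}dimethylsilane | C#CC/C=C\C(C)(C)/C=C/O[Si](C)(C)C(C)(C)C | intermediate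
12 | (1R)-6,6-dimethyl-2-methylidenecyclohex-4-ene-1-carbaldehyde | C=C1CC=CC(C)(C)[C@@H]1C=O | intermediate
13 | (S)-(−)-limonene, (4S)-1-methyl-4-(prop-1-en-2-yl)cyclohex-1-ene | C=C(C)[C@H]1CCC(C)=CC1 | starting material
14 | 2-[(1S)-4-methylcyclohex-3-en-1-yl]propane-1,2-diol (both epimers at the carbinol carbon) | CC(O)(CO)[C@H]1CCC(C)=CC1 | intermediate
15 | 1-[(1S)-4-methylcyclohex-3-en-1-yl]ethan-1-one | CC(=O)[C@H]1CCC(C)=CC1 | intermediate
16 | diethyl 1-[(1S)-4-methylcyclohex-3-en-1-yl]ethenyl phosphate | C=C(OP(=O)(OCC)OCC)[C@H]1CCC(C)=CC1 | intermediate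
17 | (4S)-4-ethynyl-1-methylcyclohex-1-ene | C#C[C@H]1CCC(C)=CC1 | intermediate
18 | dimethyl{(1E)-2-[(1S)-4-methylcyclohex-3-en-1-yl]prop-1-en-1-yl}alumane | C/C(=C\[Al](C)C)[C@H]1CCC(C)=CC1 | intermediate
19 | (4S)-4-[(1E)-1-iodoprop-1-en-2-yl]-1-methylcyclohex-1-ene | C/C(=C\I)[C@H]1CCC(C)=CC1 | intermediate
20 | (1S,4S,6R)-4-[(1E)-1-iodoprop-1-en-2-yl]-1-methyl-7-oxabicyclo[4.1.0]heptane | C/C(=C\I)[C@H]1CC[C@]2(C)O[C@@H]2C1 | intermediate
21 | (1R,4S,6S)-4-[(1E)-1-iodoprop-1-en-2-yl]-1-methyl-7-oxabicyclo[4.1.0]heptane | C/C(=C\I)[C@H]1CC[C@@]2(C)O[C@H]2C1 | intermediate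
22 | (1R,2R,4S)-4-[(1E)-1-iodoprop-1-en-2-yl]-1-methylcyclohexane-1,2-diol | C/C(=C\I)[C@H]1CC[C@@](C)(O)[C@H](O)C1 | intermediate
23 | (1R,2R,5S)-2-hydroxy-5-[(1E)-1-iodoprop-1-en-2-yl]-2-methylcyclohexyl chloromethanesulfonate | C/C(=C\I)[C@H]1CC[C@@](C)(O)[C@H](OS(=O)(=O)CCl)C1 | intermediate
24 | (1R,2R,5S)-5-[(1E)-1-iodoprop-1-en-2-yl]-2-methyl-2-[(trimethylsilyl)oxy]cyclohexyl chloromethanesulfonate | C/C(=C\I)[C@H]1CC[C@@](C)(O[Si](C)(C)C)[C@H](OS(=O)(=O)CCl)C1 | intermediate
25 | {[(1R,2S,4S)-2-bromo-4-[(1E)-1-iodoprop-1-en-2-yl]-1-methylcyclohexyl]oxy}trimethylsilane | C/C(=C\I)[C@H]1CC[C@@](C)(O[Si](C)(C)C)[C@@H](Br)C1 | intermediate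
26 | (1R,2S,4S)-2-bromo-4-[(1E)-1-iodoprop-1-en-2-yl]-1-methylcyclohexan-1-ol | C/C(=C\I)[C@H]1CC[C@@](C)(O)[C@@H](Br)C1 | intermediate
27 | {(1E)-2-[(1S,3S,4R)-3-bromo-4-hydroxy-4-methylcyclohexyl]prop-1-en-1-yl}dichlorochromium | C/C(=C\[Cr](Cl)Cl)[C@H]1CC[C@@](C)(O)[C@@H](Br)C1 | intermediate
28 | (1R,2S,4S)-2-bromo-4-{(2E,4R)-4-[(1R)-6,6-dimethyl-2-methylidenecyclohex-4-en-1-yl]-4-hydroxybut-2-en-2-yl}-1-methylcyclohexan-1-ol | C=C1CC=CC(C)(C)[C@@H]1[C@H](O)/C=C(\C)[C@H]1CC[C@@](C)(O)[C@@H](Br)C1 | target

Total step count: 14. Longest linear sequence: 7 steps (step 1 or 2, then 3 to 7 and 14; the ring B branch, steps 8 to 14, is equally long).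

Steps most likely to fail

1. Step 7.
- **Risk:** The chiral ligand on a linear two-coordinate gold centre sits far from C6 and may discriminate poorly between the two faces of the enol silane. The six-membered closure may be slow enough for alcohol addition to the alkyne or protodesilylation of the enol silane to take over. Traces of acid may also move the product alkenes into conjugation with the aldehyde.
- **Fallback (known chemistry, no asymmetric catalysis):** Setting out from 11, the closure is run with the achiral catalyst Ph3PAuCl/AgSbF6 and i-PrOH in CH2Cl2. This is the established racemic 6-exo Conia-ene reaction of silyl enol ethers, and it should give racemic 6,6-dimethyl-2-methylidenecyclohex-4-ene-1-carbaldehyde F1. Coupling of F1 with enantiopure 26 under the conditions of step 14 turns the two antipodes into diastereomers. These are 28 and (1R,2S,4S)-2-bromo-4-{(2E,4S)-4-[(1S)-6,6-dimethyl-2-methylidenecyclohex-4-en-1-yl]-4-hydroxybut-2-en-2-yl}-1-methylcyclohexan-1-ol F2, which are separated by chromatography. The route is rejoined at 28, at the price of half of the ring A material.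

2. Step 13.
- **Risk:** Bromide has to approach C14 alongside the axial C13 oxygen substituent. The displacement may therefore be overtaken by E2 loss of the sulfonate towards C15. It may also be overtaken by participation of the C13 oxygen, with loss of the silyl group and epoxide closure, which would end in the trans bromohydrin.
- **Fallback:** The C14–Br bond is made from alkene 19 by a net syn addition through selenium.
  - Hydroxyselenenylation with N-(phenylselanyl)phthalimide, water and catalytic camphorsulfonic acid in CH2Cl2 adds OH to C13 and PhSe to C14 in the trans-diaxial sense. This should give (1R,2R,4S)-4-[(1E)-1-iodoprop-1-en-2-yl]-1-methyl-2-(phenylselanyl)cyclohexan-1-ol F3.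
  - TMSOTf and 2,6-lutidine give trimethyl{[(1R,2R,4S)-4-[(1E)-1-iodoprop-1-en-2-yl]-1-methyl-2-(phenylselanyl)cyclohexyl]oxy}silane F4.
  - Bromine in CH2Cl2 at −78 °C converts the selenide into its tetravalent selenium dibromide. This is a far better leaving group, and bromide displaces it with inversion at low temperature.
  - The sequence comes back to the route at 25, which is desilylated to 26 as in step 13.

3. Step 14.
- **Risk:** Facial selectivity at the aldehyde may be modest, because both flanking ring carbons (C5 and C1) are bulky. Slow coupling would give the aldehyde time to slip into conjugation or divalent chromium time to attack the C–Br bond.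
- **Fallback:** C7 is set by reagent-controlled ketone reduction instead of by substrate-controlled addition. Setting out from 12 and 26, the coupling is accepted as a mixture of 28 and its epimer (1R,2S,4S)-2-bromo-4-{(2E,4S)-4-[(1R)-6,6-dimethyl-2-methylidenecyclohex-4-en-1-yl]-4-hydroxybut-2-en-2-yl}-1-methylcyclohexan-1-ol F5. The mixture is oxidised with Dess–Martin periodinane (NaHCO3-buffered, CH2Cl2, 0 °C) to (2E)-3-[(1S,3S,4R)-3-bromo-4-hydroxy-4-methylcyclohexyl]-1-[(1R)-6,6-dimethyl-2-methylidenecyclohex-4-en-1-yl]but-2-en-1-one F6. Corey–Bakshi–Shibata reduction with the appropriate enantiomer of the Me-CBS oxazaborolidine and catecholborane in toluene at −78 °C then returns to 28. Here the ring carbon C6 or the alkenyl arm may act as the large group, and both antipodes of the catalyst are at hand.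

Further compounds
F1 | step 7 | racemic 6,6-dimethyl-2-methylidenecyclohex-4-ene-1-carbaldehyde | C=C1CC=CC(C)(C)C1C=O
F2 | step 7 | (1R,2S,4S)-2-bromo-4-{(2E,4S)-4-[(1S)-6,6-dimethyl-2-methylidenecyclohex-4-en-1-yl]-4-hydroxybut-2-en-2-yl}-1-methylcyclohexan-1-ol | C=C1CC=CC(C)(C)[C@H]1[C@@H](O)/C=C(\C)[C@H]1CC[C@@](C)(O)[C@@H](Br)C1
F3 | step 13 | (1R,2R,4S)-4-[(1E)-1-iodoprop-1-en-2-yl]-1-methyl-2-(phenylselanyl)cyclohexan-1-ol | C/C(=C\I)[C@H]1CC[C@@](C)(O)[C@H]([Se]c2ccccc2)C1
F4 | step 13 | trimethyl{[(1R,2R,4S)-4-[(1E)-1-iodoprop-1-en-2-yl]-1-methyl-2-(phenylselanyl)cyclohexyl]oxy}silane | C/C(=C\I)[C@H]1CC[C@@](C)(O[Si](C)(C)C)[C@H]([Se]c2ccccc2)C1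
F5 | step 14 | (1R,2S,4S)-2-bromo-4-{(2E,4S)-4-[(1R)-6,6-dimethyl-2-methylidenecyclohex-4-en-1-yl]-4-hydroxybut-2-en-2-yl}-1-methylcyclohexan-1-ol | C=C1CC=CC(C)(C)[C@@H]1[C@@H](O)/C=C(\C)[C@H]1CC[C@@](C)(O)[C@@H](Br)C1
F6 | step 14 | (2E)-3-[(1S,3S,4R)-3-bromo-4-hydroxy-4-methylcyclohexyl]-1-[(1R)-6,6-dimethyl-2-methylidenecyclohex-4-en-1-yl]but-2-en-1-one | C=C1CC=CC(C)(C)[C@@H]1C(=O)/C=C(\C)[C@H]1CC[C@@](C)(O)[C@@H](Br)C1
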